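**Plan**

- Retrosynthesis: the C3–C1' bond to ring B is cut first, giving a chroman-4-one and an aryl bromide; the C4 carbonyl is taken back to a CH2 group; ring A is then opened at C5–C4a and C8–C8a, which leads to dimethyl squarate and C6-metalated 3,4-dihydro-2H-pyran.
- Enabling feature: C5, C6, C7 and C8 of ring A all carry oxygen, with the C5 hydroxyl para to the C8 methoxy (a hydroquinone monomethyl ether). These four carbons map onto a squarate, while C4a and the O1-bearing C8a map onto the enol ether double bond of dihydropyran.
- Forward order: the pyran ring is present from the start; C8–C8a is made by organolithium addition; ring A closes through C5–C4a in the thermal ring expansion; then C4 is oxidised, C3 is arylated, C2–C3 is dehydrogenated and both benzyl ethers are removed.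
- Stereochemistry: the target has no stereocentre; the centres that appear on the way (cyclobutenone C4, dienone C4a, chromanol C4, isoflavanone C3) are racemic and are all erased.

Key step: step 2

**Route**

Step 1
Reactants: 1 dimethyl squarate; 2 3,4-dihydro-2H-pyran
Product: 5 rac-4-(3,4-dihydro-2H-pyran-6-yl)-2,3,4-trimethoxycyclobut-2-en-1-one, via 6-lithio-3,4-dihydro-2H-pyran 3 (not isolated), via lithium alkoxide adduct 4 (not isolated)
Conditions: 2, t-BuLi (tert-butyllithium), THF, −78 to 0 °C; then 1, THF, −78 °C; then MeOTf, −78 °C to rt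
Reagents that add atoms: methyl trifluoromethanesulfonate (MeOTf), COS(=O)(=O)C(F)(F)F
Why: tert-Butyllithium removes the oxygen-activated vinylic C6 proton of the enol ether, the alkenyllithium 3 adds 1,2 to one of the two equivalent carbonyl groups of 1 at low temperature, and the lithium alkoxide 4 is O-methylated in the same flask by methyl triflate (squarate 1,2-addition with alkoxide trapping); the quaternary carbon forms as a racemate and is consumed in step 2.

Step 2
Reactants: 5 rac-4-(3,4-dihydro-2H-pyran-6-yl)-2,3,4-trimethoxycyclobut-2-en-1-one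
Product: 8 6,7,8-trimethoxychroman-5-ol, via dienylketene 6 (not isolated), via cyclohexadienone 7 (not isolated)
Conditions: degassed toluene, 110 °C, Ar
Reagents that add atoms: none
Why: Heat should open the cyclobutenone by a conrotatory four-electron electrocyclic cleavage of the C1–C4 bond to dienylketene 6, whose ketene carbon (future C5) then bonds to the β-carbon of the enol ether (future C4a) to give cyclohexadienone 7, which enolises to the aromatic phenol 8. The closest known reaction type is the thermal ring expansion of squarate-derived 4-alkenyl-4-alkoxycyclobutenones to hydroquinone monoethers (Moore rearrangement). Ring A is the only ring formed and it closes by a thermal disrotatory six-electron electrocyclisation through the new C5–C4a bond; the pyran ring is carried in intact. No stereocentre is created in the product, since the quaternary carbon of 5 becomes aromatic C8 and the transient C4a centre of 7 is lost on tautomerisation. The step needs the dihydropyranyl group to rotate inward so that it lies cis to the ketene, and this torquoselectivity is secured by the C4 methoxy donor, which rotates outward. Regiochemistry is fixed by connectivity: the ketene oxygen becomes the free C5 hydroxyl next to C4a, the methylated carbinol oxygen becomes the C8 methoxy next to O1, and the two squarate methoxy groups end up at C6 and C7.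

Step 3
Reactants: 8 6,7,8-trimethoxychroman-5-ol
Product: 9 5-(benzyloxy)-6,7,8-trimethoxychroman
Conditions: BnBr, K2CO3, DMF, rt, Ar
Reagents that add atoms: benzyl bromide, BrCc1ccccc1
Why: Williamson etherification of the phenoxide caps the oxidation-prone hydroquinone monoether; benzyl is chosen because it tolerates the base and palladium of step 6 and leaves together with the ring B benzyl group in step 8.

Step 4
Reactants: 9 5-(benzyloxy)-6,7,8-trimethoxychroman
Product: 11 5-(benzyloxy)-6,7,8-trimethoxychroman-4-one, via chroman-4-ol 10 (not isolated)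
Conditions: DDQ (2.5 equiv), 1,4-dioxane/H2O, 0 °C to rt
Reagents that add atoms: water, O
Why: DDQ benzylic oxidation in wet solvent, as known for C4 of 5,7-dialkoxychromans and flavans: hydride is abstracted from C4, whose cation is stabilised by three ring oxygens (O1 and the C5 ether ortho, the C7 methoxy para), water captures it to give 10, and a second equivalent of DDQ oxidises this electron-rich benzylic alcohol to the ketone, which then deactivates the ring; C2 and the benzyl ether methylene lack this stabilisation.

Step 5
Reactants: 12 3-bromo-2-methoxyphenol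
Product: 13 1-(benzyloxy)-3-bromo-2-methoxybenzene
Conditions: BnBr, K2CO3, acetone, reflux
Reagents that add atoms: benzyl bromide, BrCc1ccccc1
Why: Williamson etherification of an unhindered phenol; the benzyl ether masks the future 3'-hydroxyl against the strong base of step 6.

Step 6
Reactants: 11 5-(benzyloxy)-6,7,8-trimethoxychroman-4-one; 13 1-(benzyloxy)-3-bromo-2-methoxybenzene
Product: 14 rac-5-(benzyloxy)-3-[3-(benzyloxy)-2-methoxyphenyl]-6,7,8-trimethoxychroman-4-one
Conditions: Pd(OAc)2 (5 mol%), [(t-Bu)3PH]BF4 (10 mol%), NaOt-Bu (sodium tert-butoxide), toluene, 70 °C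
Reagents that add atoms: none
Why: Palladium-catalysed α-arylation of a ketone enolate (Buchwald–Hartwig type), known for chroman-4-ones: 13 adds oxidatively to zerovalent palladium, the C3 enolate of 11 (the only enolisable position) displaces bromide, and reductive elimination from the bulky phosphine complex forms C3–C1'; the product rests as a hindered enolate, which prevents a second arylation, and the new C3 centre is racemic and removed in step 7.

Step 7
Reactants: 14 rac-5-(benzyloxy)-3-[3-(benzyloxy)-2-methoxyphenyl]-6,7,8-trimethoxychroman-4-one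
Product: 15 5-(benzyloxy)-3-[3-(benzyloxy)-2-methoxyphenyl]-6,7,8-trimethoxy-4H-chromen-4-one
Conditions: DDQ (1.5 equiv), 1,4-dioxane, 100 °C
Reagents that add atoms: none
Why: DDQ dehydrogenation of an isoflavanone to the isoflavone, a standard oxidation: hydride loss from C2 of the enolised ketone, assisted by O1, and proton loss give the conjugated 4-pyranone; the benzyl ethers have no comparably activated C–H bond.

Step 8
Reactants: 15 5-(benzyloxy)-3-[3-(benzyloxy)-2-methoxyphenyl]-6,7,8-trimethoxy-4H-chromen-4-one
Product: 16 5,3'-dihydroxy-6,7,8,2'-tetramethoxyisoflavone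
Conditions: H2 (1 atm), Pd/C (palladium on carbon), EtOAc/MeOH, rt, stopped when 15 is consumed
Reagents that add atoms: none
Why: Catalytic hydrogenolysis cleaves both aryl benzyl ethers, while the aryl methyl ethers are inert and the C2–C3 double bond of the pyranone is reduced much more slowly at ambient pressure.

**Compound list**

1 | dimethyl squarate (3,4-dimethoxycyclobut-3-ene-1,2-dione) | COC1=C(OC)C(=O)C1=O | starting material
2 | 3,4-dihydro-2H-pyran | C1CC=COC1 | starting material
3 | 6-lithio-3,4-dihydro-2H-pyran | [Li]C1=CCCCO1 | intermediate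
4 | lithium 1-(3,4-dihydro-2H-pyran-6-yl)-2,3-dimethoxy-4-oxocyclobut-2-en-1-olate (racemic) | COC1=C(OC)C(O[Li])(C2=CCCCO2)C1=O | intermediate
5 | rac-4-(3,4-dihydro-2H-pyran-6-yl)-2,3,4-trimethoxycyclobut-2-en-1-one | COC1=C(OC)C(OC)(C2=CCCCO2)C1=O | intermediate
6 | (3Z)-4-(3,4-dihydro-2H-pyran-6-yl)-2,3,4-trimethoxybuta-1,3-dien-1-one (dienylketene, dihydropyranyl cis to the ketene) | O=C=C(OC)/C(OC)=C(OC)\C1=CCCCO1 | intermediate
7 | rac-6,7,8-trimethoxy-2,3,4,4a-tetrahydro-5H-chromen-5-one | COC1=C(OC)C(OC)=C2OCCCC2C1=O | intermediate
8 | 6,7,8-trimethoxychroman-5-ol | COc1c(OC)c(OC)c2OCCCc2c1O | intermediate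
9 | 5-(benzyloxy)-6,7,8-trimethoxychroman | COc1c(OC)c(OC)c2OCCCc2c1OCc1ccccc1 | intermediate
10 | rac-5-(benzyloxy)-6,7,8-trimethoxychroman-4-ol | COc1c(OC)c(OC)c2OCCC(O)c2c1OCc1ccccc1 | intermediate
11 | 5-(benzyloxy)-6,7,8-trimethoxychroman-4-one | COc1c(OC)c(OC)c2OCCC(=O)c2c1OCc1ccccc1 | intermediate
12 | 3-bromo-2-methoxyphenol | COc1c(O)cccc1Br | starting material
13 | 1-(benzyloxy)-3-bromo-2-methoxybenzene | COc1c(OCc2ccccc2)cccc1Br | intermediate
14 | rac-5-(benzyloxy)-3-[3-(benzyloxy)-2-methoxyphenyl]-6,7,8-trimethoxychroman-4-one | COc1c(OC)c(OC)c2OCC(c3cccc(OCc4ccccc4)c3OC)C(=O)c2c1OCc1ccccc1 | intermediate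
15 | 5-(benzyloxy)-3-[3-(benzyloxy)-2-methoxyphenyl]-6,7,8-trimethoxy-4H-chromen-4-one | COc1c(OC)c(OC)c2occ(-c3cccc(OCc4ccccc4)c3OC)c(=O)c2c1OCc1ccccc1 | intermediate
16 | 5,3'-dihydroxy-6,7,8,2'-tetramethoxyisoflavone (5-hydroxy-3-(3-hydroxy-2-methoxyphenyl)-6,7,8-trimethoxy-4H-chromen-4-one) | COc1c(O)cccc1-c1coc2c(OC)c(OC)c(OC)c(O)c2c1=O | target

**Step count and risks**

Total step count: 8. Longest linear sequence: 7 (steps 1, 2, 3, 4, 6, 7, 8); step 5 is the one-step side branch.

Steps most likely to fail:

Step 4. After hydride abstraction the C4 cation may lose a C3 proton instead of being captured by water; the 2H-chromene so formed would be oxidised further to a benzopyrylium ion and degrade, and one-electron oxidation of the penta-oxygenated ring by DDQ is a second drain. The fallback moves the oxidation to a substrate without a benzyl ether and uses hydrogen-atom abstraction instead of hydride abstraction. It sets out from 8: acetylation (Ac2O, pyridine, rt) should give 6,7,8-trimethoxychroman-5-yl acetate F1. Chromium-catalysed benzylic oxidation (catalytic CrO3, t-BuOOH, CH2Cl2, rt) should then give 6,7,8-trimethoxy-4-oxochroman-5-yl acetate F2. Methanolysis (K2CO3, MeOH, rt) should give 5-hydroxy-6,7,8-trimethoxychroman-4-one F3, and benzylation of this chelated phenol (BnBr, K2CO3, DMF, 60 °C) comes back to the route at 11.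

Step 6. The chromanone enolate may open by β-elimination of the C8a phenoxide (retro-oxa-Michael), and the ortho-methoxy bromide couples slowly, so enolate decay may outrun arylation. The fallback forms C3–C1' by Suzuki–Miyaura coupling at the chromone oxidation level. It sets out from 11: pyridinium tribromide (2.2 equiv, CH2Cl2/AcOH, rt) should brominate C3 twice, passing through rac-5-(benzyloxy)-3-bromo-6,7,8-trimethoxychroman-4-one F4, which is not isolated, to 5-(benzyloxy)-3,3-dibromo-6,7,8-trimethoxychroman-4-one F5. Triethylamine (CH2Cl2, rt) should then eliminate HBr to give 5-(benzyloxy)-3-bromo-6,7,8-trimethoxy-4H-chromen-4-one F6. In parallel, Miyaura borylation of 13 (bis(pinacolato)diboron, PdCl2(dppf), that is [1,1'-bis(diphenylphosphino)ferrocene]palladium dichloride, KOAc, 1,4-dioxane, 80 °C) should give 2-[3-(benzyloxy)-2-methoxyphenyl]-4,4,5,5-tetramethyl-1,3,2-dioxaborolane F7. Coupling of the bromochromone with the boronate (Pd(PPh3)4, Na2CO3, DME/H2O, 80 °C) comes back to the route at 15, so 14 and step 7 are bypassed.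

Step 8. Saturation of the C2–C3 double bond of the pyranone may compete with hydrogenolysis, especially while the hindered C5 benzyl ether is still in place. The fallback is a Lewis-acid debenzylation without hydrogen. It sets out from 15: BCl3 with pentamethylbenzene as cation scavenger (CH2Cl2, −78 °C) should cleave both benzyl ethers and spare the methyl ethers, arriving directly at 16; no new compound arises on this path (F0).

**Further compounds**

F1 | step 4 | 6,7,8-trimethoxychroman-5-yl acetate | COc1c(OC)c(OC)c2OCCCc2c1OC(C)=O
F2 | step 4 | 6,7,8-trimethoxy-4-oxochroman-5-yl acetate | COc1c(OC)c(OC)c2OCCC(=O)c2c1OC(C)=O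
F3 | step 4 | 5-hydroxy-6,7,8-trimethoxychroman-4-one | COc1c(OC)c(OC)c2OCCC(=O)c2c1O
F4 | step 6 | rac-5-(benzyloxy)-3-bromo-6,7,8-trimethoxychroman-4-one | COc1c(OC)c(OC)c2OCC(Br)C(=O)c2c1OCc1ccccc1
F5 | step 6 | 5-(benzyloxy)-3,3-dibromo-6,7,8-trimethoxychroman-4-one | COc1c(OC)c(OC)c2OCC(Br)(Br)C(=O)c2c1OCc1ccccc1
F6 | step 6 | 5-(benzyloxy)-3-bromo-6,7,8-trimethoxy-4H-chromen-4-one | COc1c(OC)c(OC)c2occ(Br)c(=O)c2c1OCc1ccccc1
F7 | step 6 | 2-[3-(benzyloxy)-2-methoxyphenyl]-4,4,5,5-tetramethyl-1,3,2-dioxaborolane | COc1c(OCc2ccccc2)cccc1B1OC(C)(C)C(C)(C)O1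
F0 | step 8 | none | none
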